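Locants: ring C1 (carries the chain), C2 (CH2), C3–C4 (oxirane, CH3 on C4), C5 and C6 (angelates); chain C7 (=CH2), C8 (OAc), C9–C11 (prenyl). The enabling feature is the cis-C5/C6 diol of the six-membered carbocycle, lying between methyl-bearing C4 and chain-bearing C1: this is the 2,3-cis-dihydrodiol pattern of a para-disubstituted benzene.
Cuts, in retrosynthetic order: both angelate C–O bonds; the C3–O–C4 oxirane; the C8 acetate; C7=CH2 (back to a C7 ketone); C1–H and C2–H (back to a C1=C2 dienone); C1–C7 (alkenyl iodide + C7 aldehyde); finally C5–O and C6–O, which returns the ring to 4-iodotoluene. The C7–C11 aldehyde is cut at C9–C10 to methyl (S)-glycidate and an isobutenyl Grignard reagent.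
Forward: no carbocycle is built, since the arene becomes the ring in the first step. The chain is joined at C1 through the iodide, the diene is trimmed to the C3=C4 alkene by 1,4-reduction, C7 is methylenated, and the oxirane is the only ring closed (step 13), just before the angelates go on.
Stereochemistry: C5 and C6 from the dioxygenase; C8 from the glycidate; C1 by enolate protonation anti to the dioxolane; C3 and C4 by epoxidation directed by the C5/C6 hydroxyls.

Key step: step 1

Remark: the locants C1–C11 used below are those of the plan; in step 1 the reducing equivalents (NADH) are regenerated by the glucose-fed cells and are counted as catalytic.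

Step 1
Reactants: 1 4-iodotoluene
Product: 2 (1S,2S)-3-iodo-6-methylcyclohexa-3,5-diene-1,2-diol
Conditions: toluene dioxygenase, whole cells of recombinant E. coli (todC1C2BA, no cis-diol dehydrogenase), air, glucose feed, pH 7, 30 °C; EtOAc extraction, recrystallisation
Reagents that add atoms: dioxygen, O=O
Why: The Rieske non-haem iron(II) centre of the dioxygenase, fed two electrons from NADH through its reductase and ferredoxin, binds O2 side-on and transfers both oxygen atoms to the C5=C6 edge of the bound arene, releasing the dearomatised cis-dihydrodiol, which persists because the host lacks the diol dehydrogenase. The closest known reaction type is the whole-cell toluene dioxygenase cis-dihydroxylation of halobenzenes and para-substituted toluenes. No ring is closed; the aromatic ring becomes the carbocycle and keeps the C1(I)=C2–C3=C4(CH3) diene. C5 and C6 are cis because both C–O bonds form suprafacially from one bound O2, and their absolute configuration is set by the active-site pocket, which seats the larger para substituent (iodine) where the single substituent of a monosubstituted benzene sits, so the diol of the iodobenzene series, (1S,2S), is expected. The step needs enantiotopic-edge selectivity between an iodine-directed and a methyl-directed binding mode, and the size difference between I and CH3 is what secures it. Any antipode that does form would become a diastereomer on coupling with enantiopure 8 and would be removed by chromatography at the stage of 10.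

Step 2
Reactants: 2 (1S,2S)-3-iodo-6-methylcyclohexa-3,5-diene-1,2-diol
Product: 3 (3aS,7aS)-4-iodo-2,2,7-trimethyl-3a,7a-dihydro-1,3-benzodioxole
Conditions: Me2C(OMe)2, p-TsOH·H2O (cat.), acetone, 0 °C → rt; stored cold, used promptly
Reagents that add atoms: 2,2-dimethoxypropane, COC(C)(C)OC
Why: Acid-catalysed transketalisation of the cis-1,2-diol gives the cis-fused dioxolane without touching a stereocentre, which blocks dehydration to a phenol and shields the oxygen-bearing face of the ring for the later steps.

Step 3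
Reactants: 4 methyl (2S)-oxirane-2-carboxylate; 5 (2-methylprop-1-en-1-yl)magnesium bromide
Product: 6 methyl (2S)-2-hydroxy-5-methylhex-4-enoate
Conditions: CuI (10 mol %), THF, −40 → −20 °C; aq. NH4Cl
Reagents that add atoms: none
Why: Copper-catalysed SN2 opening of the unsubstituted epoxide carbon by the alkenyl Grignard reagent, a standard glycidate-to-α-hydroxy-ester homologation, forms C9–C10 without touching the stereocentre, so the (S) centre of 4 becomes C8.

Step 4
Reactants: 6 methyl (2S)-2-hydroxy-5-methylhex-4-enoate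
Product: 7 methyl (2S)-2-[(tert-butyldimethylsilyl)oxy]-5-methylhex-4-enoate
Conditions: TBSCl, imidazole, DMF, rt
Reagents that add atoms: tert-butyldimethylsilyl chloride, CC(C)(C)[Si](C)(C)Cl
Why: Imidazole-promoted silylation of a secondary alcohol installs an ether that should survive the chromium, periodinane, copper hydride and titanium steps and can later be removed by fluoride in the presence of the acetonide.

Step 5
Reactants: 7 methyl (2S)-2-[(tert-butyldimethylsilyl)oxy]-5-methylhex-4-enoate
Product: 8 (2S)-2-[(tert-butyldimethylsilyl)oxy]-5-methylhex-4-enal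
Conditions: DIBAL-H (1.1 equiv), CH2Cl2, −78 °C; Rochelle salt work-up; used crude
Reagents that add atoms: none
Why: Half-reduction of an α-silyloxy methyl ester with DIBAL-H at −78 °C stops at the aldehyde because the chelated aluminium hemiacetal persists until work-up, and C8 is not enolised under these conditions.

Step 6
Reactants: 3 (3aS,7aS)-4-iodo-2,2,7-trimethyl-3a,7a-dihydro-1,3-benzodioxole; 8 (2S)-2-[(tert-butyldimethylsilyl)oxy]-5-methylhex-4-enal
Product: 9 (2S)-2-[(tert-butyldimethylsilyl)oxy]-5-methyl-1-[(3aR,7aS)-2,2,7-trimethyl-3a,7a-dihydro-1,3-benzodioxol-4-yl]hex-4-en-1-ol (both C7 epimers)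
Conditions: CrCl2 (4 equiv), NiCl2 (1 mol %), DMSO/THF, rt
Reagents that add atoms: none
Why: In this Nozaki–Hiyama–Kishi coupling nickel inserts into the C1–I bond and hands the alkenyl group to chromium(III), which adds to the aldehyde without any base, so the C1–C7 bond forms with C8 intact, while the uncontrolled C7 carbinol centre is erased in step 7.

Step 7
Reactants: 9 (2S)-2-[(tert-butyldimethylsilyl)oxy]-5-methyl-1-[(3aR,7aS)-2,2,7-trimethyl-3a,7a-dihydro-1,3-benzodioxol-4-yl]hex-4-en-1-ol
Product: 10 (2S)-2-[(tert-butyldimethylsilyl)oxy]-5-methyl-1-[(3aR,7aS)-2,2,7-trimethyl-3a,7a-dihydro-1,3-benzodioxol-4-yl]hex-4-en-1-one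
Conditions: Dess–Martin periodinane, pyridine, CH2Cl2, 0 °C → rt
Reagents that add atoms: none
Why: Dess–Martin oxidation of the dienylic secondary alcohol under buffered, non-basic conditions converges both C7 epimers on one dienone and leaves the α-silyloxy centre C8 untouched.

Step 8
Reactants: 10 (2S)-2-[(tert-butyldimethylsilyl)oxy]-5-methyl-1-[(3aR,7aS)-2,2,7-trimethyl-3a,7a-dihydro-1,3-benzodioxol-4-yl]hex-4-en-1-one
Product: 11 (2S)-2-[(tert-butyldimethylsilyl)oxy]-5-methyl-1-[(3aR,4R,7aS)-2,2,7-trimethyl-3a,4,5,7a-tetrahydro-1,3-benzodioxol-4-yl]hex-4-en-1-one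
Conditions: [(Ph3P)CuH]6 (0.4 equiv), H2O (5 equiv), degassed toluene/THF, rt
Reagents that add atoms: none
Why: Copper hydride conjugate reduction should deliver hydride to the β-carbon C2, since the δ-carbon C4 is fully substituted and hindered, and the copper enolate is protonated in situ by water at C1 from the face anti to the dioxolane oxygens, which places the acyl chain cis to the C6 oxygen under kinetic substrate control.

Step 9
Reactants: 11 (2S)-2-[(tert-butyldimethylsilyl)oxy]-5-methyl-1-[(3aR,4R,7aS)-2,2,7-trimethyl-3a,4,5,7a-tetrahydro-1,3-benzodioxol-4-yl]hex-4-en-1-one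
Product: 12 tert-butyldimethyl{[(3S)-6-methyl-2-[(3aR,4S,7aS)-2,2,7-trimethyl-3a,4,5,7a-tetrahydro-1,3-benzodioxol-4-yl]hepta-1,5-dien-3-yl]oxy}silane
Conditions: Cp2TiMe2 (3 equiv), toluene/THF, 65 °C, dark
Reagents that add atoms: dimethyltitanocene, [CH3-].[CH3-].[Ti+4].c1cc[cH-]c1.c1cc[cH-]c1
Why: Petasis methylenation proceeds through thermally generated Cp2Ti=CH2 by [2+2] addition and cycloreversion under non-basic conditions, so the hindered, enolisable β-alkoxy ketone should become the 1,1-disubstituted alkene without epimerisation at C1 or C8 and without elimination of the C6 oxygen.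

Step 10
Reactants: 12 tert-butyldimethyl{[(3S)-6-methyl-2-[(3aR,4S,7aS)-2,2,7-trimethyl-3a,4,5,7a-tetrahydro-1,3-benzodioxol-4-yl]hepta-1,5-dien-3-yl]oxy}silane
Product: 13 (3S)-6-methyl-2-[(3aR,4S,7aS)-2,2,7-trimethyl-3a,4,5,7a-tetrahydro-1,3-benzodioxol-4-yl]hepta-1,5-dien-3-ol
Conditions: TBAF, THF, 0 °C → rt
Reagents that add atoms: none
Why: Fluoride cleaves the Si–O bond of the secondary silyl ether while the acetonide and the three alkenes are inert, and no base-sensitive carbonyl group is left at this stage.

Step 11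
Reactants: 13 (3S)-6-methyl-2-[(3aR,4S,7aS)-2,2,7-trimethyl-3a,4,5,7a-tetrahydro-1,3-benzodioxol-4-yl]hepta-1,5-dien-3-ol
Product: 14 (3S)-6-methyl-2-[(3aR,4S,7aS)-2,2,7-trimethyl-3a,4,5,7a-tetrahydro-1,3-benzodioxol-4-yl]hepta-1,5-dien-3-yl acetate
Conditions: Ac2O, pyridine, DMAP (cat.), CH2Cl2, rt
Reagents that add atoms: acetic anhydride, CC(=O)OC(C)=O
Why: DMAP-catalysed O-acetylation of the only free hydroxyl puts the C8 acetate in place with retention, before the C5 and C6 hydroxyls are uncovered.

Step 12
Reactants: 14 (3S)-6-methyl-2-[(3aR,4S,7aS)-2,2,7-trimethyl-3a,4,5,7a-tetrahydro-1,3-benzodioxol-4-yl]hepta-1,5-dien-3-yl acetate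
Product: 15 (3S)-2-[(1S,5S,6R)-5,6-dihydroxy-4-methylcyclohex-3-en-1-yl]-6-methylhepta-1,5-dien-3-yl acetate
Conditions: AcOH/H2O (4:1), 40 °C
Reagents that add atoms: none
Why: Mild aqueous-acid hydrolysis of the isopropylidene acetal frees the cis-diol, conditions that the acetate and the di- and trisubstituted alkenes are expected to tolerate.

Step 13
Reactants: 15 (3S)-2-[(1S,5S,6R)-5,6-dihydroxy-4-methylcyclohex-3-en-1-yl]-6-methylhepta-1,5-dien-3-yl acetate
Product: 16 (3S)-2-[(1R,2R,3R,4S,6S)-2,3-dihydroxy-1-methyl-7-oxabicyclo[4.1.0]heptan-4-yl]-6-methylhepta-1,5-dien-3-yl acetate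
Conditions: VO(acac)2 (5 mol %), t-BuOOH (in decane), CH2Cl2, 0 °C → rt
Reagents that add atoms: tert-butyl hydroperoxide, CC(C)(C)OO
Why: In this vanadium-catalysed hydroxyl-directed epoxidation the allylic C5–OH, supported by the cis C6–OH, binds the vanadium alkyl peroxide and delivers oxygen to the C3=C4 face syn to both hydroxyls, which sets C3 and C4, while the prenyl alkene has no nearby hydroxyl and the merely homoallylic exo-methylene should react far more slowly.

Step 14
Reactants: 16 (3S)-2-[(1R,2R,3R,4S,6S)-2,3-dihydroxy-1-methyl-7-oxabicyclo[4.1.0]heptan-4-yl]-6-methylhepta-1,5-dien-3-yl acetate; 17 angelic acid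
Product: 20 target CNP0188566.2 (C5/C6 bis-angelate of 16), via angelic 2,4,6-trichlorobenzoic anhydride 18 (not isolated), via C5 mono-angelate 19 (not isolated)
Conditions: 17 (3 equiv), 2,4,6-trichlorobenzoyl chloride, Et3N, toluene, rt, Et3N·HCl filtered off; then 16, toluene, 75 °C
Reagents that add atoms: none
Why: Yamaguchi-type mixed-anhydride acylation without a nucleophilic catalyst transfers the angeloyl group to the equatorial C5 hydroxyl first and then to C6, and because no conjugate addition–elimination pathway is opened the Z geometry of the acid should be retained in both esters.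

Compound list
1 | 4-iodotoluene | Cc1ccc(I)cc1 | starting material
2 | (1S,2S)-3-iodo-6-methylcyclohexa-3,5-diene-1,2-diol | IC1=CC=C(C)[C@H](O)[C@@H]1O | intermediate
3 | (3aS,7aS)-4-iodo-2,2,7-trimethyl-3a,7a-dihydro-1,3-benzodioxole | IC1=CC=C(C)[C@@H]2OC(C)(C)O[C@H]12 | intermediate
4 | methyl (2S)-oxirane-2-carboxylate (methyl (S)-glycidate) | COC(=O)[C@@H]1CO1 | starting material
5 | (2-methylprop-1-en-1-yl)magnesium bromide | CC(C)=C[Mg]Br | starting material
6 | methyl (2S)-2-hydroxy-5-methylhex-4-enoate | COC(=O)[C@H](CC=C(C)C)O | intermediate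
7 | methyl (2S)-2-[(tert-butyldimethylsilyl)oxy]-5-methylhex-4-enoate | COC(=O)[C@H](CC=C(C)C)O[Si](C)(C)C(C)(C)C | intermediate
8 | (2S)-2-[(tert-butyldimethylsilyl)oxy]-5-methylhex-4-enal | O=C[C@H](CC=C(C)C)O[Si](C)(C)C(C)(C)C | intermediate
9 | (2S)-2-[(tert-butyldimethylsilyl)oxy]-5-methyl-1-[(3aR,7aS)-2,2,7-trimethyl-3a,7a-dihydro-1,3-benzodioxol-4-yl]hex-4-en-1-ol, both C7 epimers | CC(C)=CC[C@H](O[Si](C)(C)C(C)(C)C)C(O)C1=CC=C(C)[C@@H]2OC(C)(C)O[C@H]12 | intermediate
10 | (2S)-2-[(tert-butyldimethylsilyl)oxy]-5-methyl-1-[(3aR,7aS)-2,2,7-trimethyl-3a,7a-dihydro-1,3-benzodioxol-4-yl]hex-4-en-1-one | CC(C)=CC[C@H](O[Si](C)(C)C(C)(C)C)C(=O)C1=CC=C(C)[C@@H]2OC(C)(C)O[C@H]12 | intermediate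
11 | (2S)-2-[(tert-butyldimethylsilyl)oxy]-5-methyl-1-[(3aR,4R,7aS)-2,2,7-trimethyl-3a,4,5,7a-tetrahydro-1,3-benzodioxol-4-yl]hex-4-en-1-one (acyl chain cis to the ring oxygens) | CC(C)=CC[C@H](O[Si](C)(C)C(C)(C)C)C(=O)[C@@H]1CC=C(C)[C@@H]2OC(C)(C)O[C@H]12 | intermediate
12 | tert-butyldimethyl{[(3S)-6-methyl-2-[(3aR,4S,7aS)-2,2,7-trimethyl-3a,4,5,7a-tetrahydro-1,3-benzodioxol-4-yl]hepta-1,5-dien-3-yl]oxy}silane | C=C([C@H](CC=C(C)C)O[Si](C)(C)C(C)(C)C)[C@@H]1CC=C(C)[C@@H]2OC(C)(C)O[C@H]12 | intermediate
13 | (3S)-6-methyl-2-[(3aR,4S,7aS)-2,2,7-trimethyl-3a,4,5,7a-tetrahydro-1,3-benzodioxol-4-yl]hepta-1,5-dien-3-ol | C=C([C@H](CC=C(C)C)O)[C@@H]1CC=C(C)[C@@H]2OC(C)(C)O[C@H]12 | intermediate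
14 | (3S)-6-methyl-2-[(3aR,4S,7aS)-2,2,7-trimethyl-3a,4,5,7a-tetrahydro-1,3-benzodioxol-4-yl]hepta-1,5-dien-3-yl acetate | C=C([C@H](CC=C(C)C)OC(C)=O)[C@@H]1CC=C(C)[C@@H]2OC(C)(C)O[C@H]12 | intermediate
15 | (3S)-2-[(1S,5S,6R)-5,6-dihydroxy-4-methylcyclohex-3-en-1-yl]-6-methylhepta-1,5-dien-3-yl acetate | C=C([C@H](CC=C(C)C)OC(C)=O)[C@@H]1CC=C(C)[C@H](O)[C@@H]1O | intermediate
16 | (3S)-2-[(1R,2R,3R,4S,6S)-2,3-dihydroxy-1-methyl-7-oxabicyclo[4.1.0]heptan-4-yl]-6-methylhepta-1,5-dien-3-yl acetate (oxirane, both hydroxyls and the chain on one face) | C=C([C@H](CC=C(C)C)OC(C)=O)[C@@H]1C[C@@H]2O[C@]2(C)[C@H](O)[C@@H]1O | intermediate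
17 | angelic acid, (2Z)-2-methylbut-2-enoic acid | C/C=C(/C)C(=O)O | starting material
18 | (2Z)-2-methylbut-2-enoic 2,4,6-trichlorobenzoic anhydride | C/C=C(/C)C(=O)OC(=O)c1c(Cl)cc(Cl)cc1Cl | intermediate
19 | (1S,2R,3R,4S,6S)-4-[(3S)-3-(acetyloxy)-6-methylhepta-1,5-dien-2-yl]-3-hydroxy-1-methyl-7-oxabicyclo[4.1.0]heptan-2-yl (2Z)-2-methylbut-2-enoate (C5 mono-angelate) | C=C([C@H](CC=C(C)C)OC(C)=O)[C@@H]1C[C@@H]2O[C@]2(C)[C@H](OC(=O)/C(C)=C\C)[C@@H]1O | intermediate
20 | (1S,2R,3R,4S,6S)-4-[(3S)-3-(acetyloxy)-6-methylhepta-1,5-dien-2-yl]-1-methyl-7-oxabicyclo[4.1.0]heptane-2,3-diyl bis[(2Z)-2-methylbut-2-enoate], CNP0188566.2 | C=C([C@H](CC=C(C)C)OC(C)=O)[C@@H]1C[C@@H]2O[C@]2(C)[C@H](OC(=O)/C(C)=C\C)[C@@H]1OC(=O)/C(C)=C\C | target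

Total step count: 14. Longest linear sequence: 12 steps (steps 3–14, from methyl (S)-glycidate); the arene branch runs through 11 steps (1, 2, 6–14).

Steps most likely to fail

Step 8. Hydride may be delivered in the 1,6 sense to C4 of the dienone, the copper enolate may be protonated at C1 with poor facial selectivity, or the enolate may expel the C6 oxygen before it is protonated. The fallback sets out from 10 and separates hydride delivery from the stereodefining protonation. Rhodium-catalysed 1,4-hydrosilylation (RhCl(PPh3)3, Et3SiH, benzene, 50 °C) works through Si–H oxidative addition and an oxa-allyl rhodium species on the s-cis enone, and should give the isolable triethylsilyl enol ether F1, which cannot undergo β-elimination. F1 would then be protonated at C1 in a separate operation (AcOH/THF/H2O, 0 °C, or a bulkier proton donor chosen for anti-dioxolane delivery), coming back to the route at 11.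

Step 14. The angeloyl unit may isomerise to the tigloyl (E) ester during acyl transfer, the second acylation of the hindered cis-diol may stall, or the oxirane may be opened by chloride at the reaction temperature. The fallback sets out from 16 and builds the Z-alkenes after the ester bonds are in place. Both hydroxyls would be esterified with 2-[bis(2,2,2-trifluoroethoxy)phosphoryl]propanoic acid (DCC, DMAP cat., CH2Cl2), an acylation that is known to reach hindered alcohols, to give the bis(phosphonopropanoate) F2. A double Still–Gennari olefination of F2 with acetaldehyde (KHMDS, 18-crown-6, THF, −78 °C) should then form both (Z)-2-methylbut-2-enoates under kinetic control, coming back to the route at 20.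

Step 9. Methylenation of the doubly α-branched carbonyl may be too slow, and prolonged heating with the titanium carbene may enolise the ketone, with epimerisation at C1 or loss of the C6 oxygen. The fallback sets out from 11 and replaces carbene transfer by addition–elimination. Cerium-mediated addition of (trimethylsilyl)methyllithium (CeCl3, THF, −78 °C), which tolerates hindered enolisable ketones, should give the β-hydroxysilane F3. Peterson elimination of F3 (KH, THF, 0 °C) would then give the methylene compound, coming back to the route at 12.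

Further compounds
F1 | step 8 | triethylsilyl enol ether of 11 (C7=C1 enol ether, E/Z mixture; C5, C6 and C8 as in 10) | CC[Si](CC)(CC)OC([C@H](CC=C(C)C)O[Si](C)(C)C(C)(C)C)=C1CC=C(C)[C@@H]2OC(C)(C)O[C@H]12
F2 | step 14 | C5,C6-bis{2-[bis(2,2,2-trifluoroethoxy)phosphoryl]propanoate} of 16 (phosphonate α-carbons unassigned) | C=C([C@H](CC=C(C)C)OC(C)=O)[C@@H]1C[C@@H]2O[C@]2(C)[C@H](OC(=O)C(C)P(=O)(OCC(F)(F)F)OCC(F)(F)F)[C@@H]1OC(=O)C(C)P(=O)(OCC(F)(F)F)OCC(F)(F)F
F3 | step 9 | β-hydroxysilane from 11 (C7 tertiary alcohol bearing CH2SiMe3, both C7 epimers) | C[Si](C)(C)CC(O)([C@H](CC=C(C)C)O[Si](C)(C)C(C)(C)C)[C@@H]1CC=C(C)[C@@H]2OC(C)(C)O[C@H]12
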